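**Plan**

-   Retrosynthetic cuts, in order: the C4 ketone goes back to a C4 carbinol; ring C is opened at O1–C8a (aryl ether from the primary C2 alcohol and a ring A bromide); C3–C4 is cut by an auxiliary-controlled aldol; ring B is cut at C1'–CH2 (acetate arylation) and at C5'–C(CH3)2 (Claisen), back to 2-methoxyresorcinol.
-   Forward order: ring B is dressed first (O-prenylation, silylation, Claisen shift to the 1,1-dimethylallyl group, methylation, bromination, acetate coupling) and loaded on the oxazolidinone; the aldol joins rings A and B through C3–C4; ring C closes last at O1–C8a; oxidation at C4 and desilylation finish.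
-   Enabling feature: C3 is configurationally labile only while C4 is a carbonyl, and O1–C8a is the one ring C bond remote from C3, so it can be closed under carbonate base while C4 is still a carbinol.
-   Stereochemistry: 3R comes from (S)-4-benzyl-2-oxazolidinone through the Z-boron enolate syn-aldol; the C4 carbinol centre set in the same step is sacrificial and is erased by a buffered oxidation, after which no base touches the molecule.

Key step: step 12

Remark: isoflavonoid numbering is used (ring C: O1, C2, C3, C4, C4a, C8a; ring B positions primed), the target is the 3R enantiomer, TIPS stands for triisopropylsilyl and ArB for the 3,4-dimethoxy-5-(2-methylbut-3-en-2-yl)-2-(TIPS-oxy)phenyl group.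

**Step 1**
Reactants: 1 2-methoxyresorcinol (2-methoxybenzene-1,3-diol); 2 prenyl bromide (1-bromo-3-methylbut-2-ene)
Product: 3 2-methoxy-3-[(3-methylbut-2-en-1-yl)oxy]phenol
Conditions: K2CO3, acetone, reflux; 1 in twofold excess
Reagents that add atoms: none
Why: Williamson etherification of one of two equivalent phenols, in which the excess of diol suppresses the bis-ether and unreacted 1 is recovered.

**Step 2**
Reactants: 3 2-methoxy-3-[(3-methylbut-2-en-1-yl)oxy]phenol
Product: 4 triisopropyl{2-methoxy-3-[(3-methylbut-2-en-1-yl)oxy]phenoxy}silane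
Conditions: TIPSCl, imidazole, DMF, rt
Reagents that add atoms: chlorotriisopropylsilane, CC(C)[Si](Cl)(C(C)C)C(C)C
Why: Imidazole-mediated silylation of the remaining phenol installs the bulky aryl silyl ether that is meant to stay in place until the last step.

**Step 3**
Reactants: 4 triisopropyl{2-methoxy-3-[(3-methylbut-2-en-1-yl)oxy]phenoxy}silane
Product: 6 2-methoxy-6-(2-methylbut-3-en-2-yl)-3-[(triisopropylsilyl)oxy]phenol, via ortho-dienone 5 (not isolated)
Conditions: PhNEt2, 190 °C, sealed tube
Reagents that add atoms: none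
Why: Aromatic Claisen rearrangement, in which the [3,3] shift can rearomatise only at the unsubstituted ortho carbon (the other carries OMe) and the allylic transposition turns the prenyl ether into the 1,1-dimethylallyl group.

**Step 4**
Reactants: 6 2-methoxy-6-(2-methylbut-3-en-2-yl)-3-[(triisopropylsilyl)oxy]phenol
Product: 7 [2,3-dimethoxy-4-(2-methylbut-3-en-2-yl)phenoxy]triisopropylsilane
Conditions: MeI, K2CO3, acetone, reflux
Reagents that add atoms: iodomethane, CI
Why: Williamson methylation of the hindered phenoxide with the smallest electrophile, the silyl ether being meta to it and unable to migrate.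

**Step 5**
Reactants: 7 [2,3-dimethoxy-4-(2-methylbut-3-en-2-yl)phenoxy]triisopropylsilane
Product: 8 [6-bromo-2,3-dimethoxy-4-(2-methylbut-3-en-2-yl)phenoxy]triisopropylsilane
Conditions: NBS, MeCN, 0 °C, dark
Reagents that add atoms: N-bromosuccinimide, O=C1CCC(=O)N1Br
Why: Electrophilic aromatic bromination should go to C6, which is ortho to the silyloxy group and para to the 3-methoxy group, because C5 is shielded by the quaternary carbon and the electron-rich arene should outpace the monosubstituted alkene.

**Step 6**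
Reactants: 8 [6-bromo-2,3-dimethoxy-4-(2-methylbut-3-en-2-yl)phenoxy]triisopropylsilane
Product: 9 tert-butyl ArB-acetate (tert-butyl {3,4-dimethoxy-5-(2-methylbut-3-en-2-yl)-2-[(triisopropylsilyl)oxy]phenyl}acetate)
Conditions: ClZnCH2CO2tBu (0.5 M in Et2O), Pd2(dba)3 (cat.), XPhos (2-dicyclohexylphosphino-2',4',6'-triisopropylbiphenyl, cat.), THF, 60 °C
Reagents that add atoms: 2-tert-butoxy-2-oxoethylzinc chloride, CC(C)(C)OC(=O)C[Zn]Cl
Why: Negishi-type palladium-catalysed α-arylation of a Reformatsky reagent (oxidative addition, transmetalation from zinc, reductive elimination) runs without added base and should leave the silyl ether and the alkene alone.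

**Step 7**
Reactants: 9 tert-butyl ArB-acetate
Product: 11 ArB-acetic acid ({3,4-dimethoxy-5-(2-methylbut-3-en-2-yl)-2-[(triisopropylsilyl)oxy]phenyl}acetic acid), via trimethylsilyl ester 10 (not isolated)
Conditions: TMSOTf, 2,6-lutidine, CH2Cl2, 0 °C to rt; aqueous work-up
Reagents that add atoms: none
Why: Silyl triflate-mediated tert-butyl ester cleavage (loss of isobutene to the silyl ester, hydrolysed on work-up) avoids hydroxide, which would attack the aryl silyl ether, and protic acid, which would endanger the 1,1-dimethylallyl arene.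

**Step 8**
Reactants: 11 ArB-acetic acid; 12 (S)-4-benzyl-2-oxazolidinone
Product: 14 (S)-4-benzyl-3-(ArB-acetyl)oxazolidin-2-one, via mixed pivalic anhydride 13 (not isolated)
Conditions: PivCl, Et3N, THF, −20 °C; then 12, LiCl, rt
Reagents that add atoms: none
Why: Mixed-anhydride N-acylation of the Evans auxiliary, in which the lithium-activated oxazolidinone attacks the less hindered arylacetyl carbonyl of the pivalic mixed anhydride.

**Step 9**
Reactants: 15 2-bromo-4-hydroxybenzaldehyde
Product: 16 2-bromo-4-[(triisopropylsilyl)oxy]benzaldehyde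
Conditions: TIPSCl, imidazole, CH2Cl2, rt
Reagents that add atoms: chlorotriisopropylsilane, CC(C)[Si](Cl)(C(C)C)C(C)C
Why: Imidazole-mediated silylation of the phenol, which leaves the aldehyde and the aryl bromide untouched.

**Step 10**
Reactants: 14 (S)-4-benzyl-3-(ArB-acetyl)oxazolidin-2-one; 16 2-bromo-4-[(triisopropylsilyl)oxy]benzaldehyde
Product: 19 (S)-4-benzyl-3-[(2S,3S)-3-{2-bromo-4-[(triisopropylsilyl)oxy]phenyl}-2-ArB-3-hydroxypropanoyl]oxazolidin-2-one, via dibutylboron Z-enolate 17 (not isolated), via dibutylboron aldolate 18 (not isolated)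
Conditions: Bu2BOTf, iPr2NEt, CH2Cl2, −78 to 0 °C; 16, −78 to 0 °C; pH 7 buffer, MeOH, H2O2, 0 °C
Reagents that add atoms: none
Why: Evans syn-aldol reaction, in which soft enolisation gives the Z-boron enolate and a chair Zimmerman–Traxler transition state on the face away from the benzyl group of the (S)-auxiliary sets the future C3 (2S in the adduct) and the sacrificial C4 centre (3S) in a syn relationship.

**Step 11**
Reactants: 19 syn-aldol adduct
Product: 20 (1S,2R)-1-{2-bromo-4-[(triisopropylsilyl)oxy]phenyl}-2-ArB-propane-1,3-diol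
Conditions: LiBH4, MeOH (1 equiv), THF, 0 °C
Reagents that add atoms: none
Why: Reductive cleavage of the N-acyloxazolidinone by LiBH4 at the exocyclic carbonyl frees the primary alcohol without touching the aryl bromide, the silyl ethers or the alkene, and the auxiliary is recovered.

**Step 12**
Reactants: 20 (1S,2R)-1-{2-bromo-4-[(triisopropylsilyl)oxy]phenyl}-2-ArB-propane-1,3-diol
Product: 21 trans-(3R,4S)-3-ArB-7-[(triisopropylsilyl)oxy]chroman-4-ol
Conditions: Pd(OAc)2 (5 mol%), 2-(di-tert-butylphosphino)-1,1'-binaphthyl (6 mol%), Cs2CO3, toluene, 70 °C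
Reagents that add atoms: none
Why: Pd(OAc)2 is reduced in the flask to a zerovalent palladium phosphine complex that inserts into the C8a–Br bond, carbonate-assisted exchange of bromide for the primary C2 alkoxide gives a seven-membered oxapalladacycle, and C–O reductive elimination releases the chroman and returns zerovalent palladium. The closest known reaction type is the intramolecular Buchwald–Hartwig etherification of 3-(2-bromoaryl)propan-1-ols to chromans. Ring C closes in a 6-exo sense at the aryl carbon C8a, and O1–C8a is the only new skeletal bond. No stereocentre is created: C3 and C4 are carried over from 20, and because C4 is still a carbinol C3 has no acidic hydrogen for Cs2CO3 to remove. The step needs reductive elimination to outrun β-hydride elimination of the primary alkoxide and needs the primary hydroxyl to win over the benzylic one; the bulky electron-rich di-tert-butylphosphine and the six-membered closure should secure the first, and the second follows because the C4 alkoxide can only form a five-membered chelate that would have to eliminate to a four-membered ring and that holds its C4–H bond away from palladium. The two aryl TIPS ethers are chosen because they should tolerate anhydrous carbonate in toluene.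

**Step 13**
Reactants: 21 trans-(3R,4S)-3-ArB-7-[(triisopropylsilyl)oxy]chroman-4-ol
Product: 22 (3R)-3-ArB-7-[(triisopropylsilyl)oxy]chroman-4-one
Conditions: Dess–Martin periodinane, pyridine, CH2Cl2, 0 °C to rt
Reagents that add atoms: none
Why: Dess–Martin oxidation under pyridine buffering turns the benzylic carbinol into the ketone and erases the auxiliary-derived C4 centre, without a base strong enough to enolise towards C3 and without free acid that could ionise the 7-oxygenated benzylic position.

**Step 14**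
Reactants: 22 (3R)-3-ArB-7-[(triisopropylsilyl)oxy]chroman-4-one
Product: 23 pervilleanone ((3R)-7-hydroxy-3-[2-hydroxy-3,4-dimethoxy-5-(2-methylbut-3-en-2-yl)phenyl]chroman-4-one)
Conditions: HF·pyridine, pyridine, THF, 0 °C to rt
Reagents that add atoms: none
Why: Fluoride-mediated desilylation with buffered HF·pyridine cleaves both aryl silyl ethers under weakly acidic conditions in which the C3–H of the isoflavanone should not be removed, so the 3R configuration should be kept.

**Compound list**

1 | 2-methoxyresorcinol (2-methoxybenzene-1,3-diol) | COc1c(O)cccc1O | starting material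
2 | prenyl bromide (1-bromo-3-methylbut-2-ene) | CC(C)=CCBr | starting material
3 | 2-methoxy-3-[(3-methylbut-2-en-1-yl)oxy]phenol | COc1c(O)cccc1OCC=C(C)C | intermediate
4 | triisopropyl{2-methoxy-3-[(3-methylbut-2-en-1-yl)oxy]phenoxy}silane | COc1c(O[Si](C(C)C)(C(C)C)C(C)C)cccc1OCC=C(C)C | intermediate
5 | 2-methoxy-6-(2-methylbut-3-en-2-yl)-3-[(triisopropylsilyl)oxy]cyclohexa-2,4-dien-1-one (transient, racemic at C6) | C=CC(C)(C)C1C=CC(O[Si](C(C)C)(C(C)C)C(C)C)=C(OC)C1=O | intermediate
6 | 2-methoxy-6-(2-methylbut-3-en-2-yl)-3-[(triisopropylsilyl)oxy]phenol | C=CC(C)(C)c1ccc(O[Si](C(C)C)(C(C)C)C(C)C)c(OC)c1O | intermediate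
7 | [2,3-dimethoxy-4-(2-methylbut-3-en-2-yl)phenoxy]triisopropylsilane | C=CC(C)(C)c1ccc(O[Si](C(C)C)(C(C)C)C(C)C)c(OC)c1OC | intermediate
8 | [6-bromo-2,3-dimethoxy-4-(2-methylbut-3-en-2-yl)phenoxy]triisopropylsilane | C=CC(C)(C)c1cc(Br)c(O[Si](C(C)C)(C(C)C)C(C)C)c(OC)c1OC | intermediate
9 | tert-butyl {3,4-dimethoxy-5-(2-methylbut-3-en-2-yl)-2-[(triisopropylsilyl)oxy]phenyl}acetate | C=CC(C)(C)c1cc(CC(=O)OC(C)(C)C)c(O[Si](C(C)C)(C(C)C)C(C)C)c(OC)c1OC | intermediate
10 | trimethylsilyl {3,4-dimethoxy-5-(2-methylbut-3-en-2-yl)-2-[(triisopropylsilyl)oxy]phenyl}acetate | C=CC(C)(C)c1cc(CC(=O)O[Si](C)(C)C)c(O[Si](C(C)C)(C(C)C)C(C)C)c(OC)c1OC | intermediate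
11 | {3,4-dimethoxy-5-(2-methylbut-3-en-2-yl)-2-[(triisopropylsilyl)oxy]phenyl}acetic acid | C=CC(C)(C)c1cc(CC(=O)O)c(O[Si](C(C)C)(C(C)C)C(C)C)c(OC)c1OC | intermediate
12 | (S)-4-benzyl-2-oxazolidinone | O=C1N[C@@H](Cc2ccccc2)CO1 | starting material
13 | {3,4-dimethoxy-5-(2-methylbut-3-en-2-yl)-2-[(triisopropylsilyl)oxy]phenyl}acetic pivalic anhydride | C=CC(C)(C)c1cc(CC(=O)OC(=O)C(C)(C)C)c(O[Si](C(C)C)(C(C)C)C(C)C)c(OC)c1OC | intermediate
14 | (S)-4-benzyl-3-({3,4-dimethoxy-5-(2-methylbut-3-en-2-yl)-2-[(triisopropylsilyl)oxy]phenyl}acetyl)oxazolidin-2-one | C=CC(C)(C)c1cc(CC(=O)N2C(=O)OC[C@@H]2Cc2ccccc2)c(O[Si](C(C)C)(C(C)C)C(C)C)c(OC)c1OC | intermediate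
15 | 2-bromo-4-hydroxybenzaldehyde | O=Cc1ccc(O)cc1Br | starting material
16 | 2-bromo-4-[(triisopropylsilyl)oxy]benzaldehyde | O=Cc1ccc(O[Si](C(C)C)(C(C)C)C(C)C)cc1Br | intermediate
17 | dibutylboron Z-enolate of 14 (O–B and aryl cis on the enolate double bond) | CCCCB(CCCC)O/C(=C\c1cc(C(C)(C)C=C)c(OC)c(OC)c1O[Si](C(C)C)(C(C)C)C(C)C)N1C(=O)OC[C@@H]1Cc1ccccc1 | intermediate
18 | dibutylboron aldolate of 19 (O-dibutylboryl at the carbinol oxygen) | C=CC(C)(C)c1cc([C@H](C(=O)N2C(=O)OC[C@@H]2Cc2ccccc2)[C@H](OB(CCCC)CCCC)c2ccc(O[Si](C(C)C)(C(C)C)C(C)C)cc2Br)c(O[Si](C(C)C)(C(C)C)C(C)C)c(OC)c1OC | intermediate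
19 | (S)-4-benzyl-3-[(2S,3S)-3-{2-bromo-4-[(triisopropylsilyl)oxy]phenyl}-2-{3,4-dimethoxy-5-(2-methylbut-3-en-2-yl)-2-[(triisopropylsilyl)oxy]phenyl}-3-hydroxypropanoyl]oxazolidin-2-one | C=CC(C)(C)c1cc([C@H](C(=O)N2C(=O)OC[C@@H]2Cc2ccccc2)[C@H](O)c2ccc(O[Si](C(C)C)(C(C)C)C(C)C)cc2Br)c(O[Si](C(C)C)(C(C)C)C(C)C)c(OC)c1OC | intermediate
20 | (1S,2R)-1-{2-bromo-4-[(triisopropylsilyl)oxy]phenyl}-2-{3,4-dimethoxy-5-(2-methylbut-3-en-2-yl)-2-[(triisopropylsilyl)oxy]phenyl}propane-1,3-diol | C=CC(C)(C)c1cc([C@H](CO)[C@H](O)c2ccc(O[Si](C(C)C)(C(C)C)C(C)C)cc2Br)c(O[Si](C(C)C)(C(C)C)C(C)C)c(OC)c1OC | intermediate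
21 | trans-(3R,4S)-3-{3,4-dimethoxy-5-(2-methylbut-3-en-2-yl)-2-[(triisopropylsilyl)oxy]phenyl}-7-[(triisopropylsilyl)oxy]chroman-4-ol | C=CC(C)(C)c1cc([C@@H]2COc3cc(O[Si](C(C)C)(C(C)C)C(C)C)ccc3[C@H]2O)c(O[Si](C(C)C)(C(C)C)C(C)C)c(OC)c1OC | intermediate
22 | (3R)-3-{3,4-dimethoxy-5-(2-methylbut-3-en-2-yl)-2-[(triisopropylsilyl)oxy]phenyl}-7-[(triisopropylsilyl)oxy]chroman-4-one | C=CC(C)(C)c1cc([C@@H]2COc3cc(O[Si](C(C)C)(C(C)C)C(C)C)ccc3C2=O)c(O[Si](C(C)C)(C(C)C)C(C)C)c(OC)c1OC | intermediate
23 | pervilleanone, (3R)-7-hydroxy-3-[2-hydroxy-3,4-dimethoxy-5-(2-methylbut-3-en-2-yl)phenyl]chroman-4-one | C=CC(C)(C)c1cc([C@@H]2COc3cc(O)ccc3C2=O)c(O)c(OC)c1OC | target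

**Count and risks**

Total step count: 14. Longest linear sequence: 13 steps (steps 1 to 8, then 10 to 14).

The three steps most likely to fail:

Step 12. The unprotected benzylic C4 hydroxyl may be engaged by the arylpalladium intermediate; β-hydride elimination would then reduce the C8a–Br bond and oxidise C4, so that debromination competes with C–O reductive elimination. The fallback sets out from 19 and masks that hydroxyl before the auxiliary is removed. TESOTf and 2,6-lutidine in CH2Cl2 at −78 °C should give the triethylsilyl ether of the aldol adduct F1. LiBH4 with MeOH in THF at 0 °C should then release the primary alcohol F2. The same Pd(OAc)2, phosphine and Cs2CO3 etherification, now with a single free hydroxyl, should close ring C to the 4-O-triethylsilyl isoflavan F3. HF·pyridine buffered with pyridine in THF at 0 °C, stopped as soon as the alkyl silyl ether is consumed, should cleave the triethylsilyl ether ahead of the two hindered aryl TIPS ethers, and the sequence comes back to the route at 21.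

Step 3. At the rearrangement temperature the newly formed ortho-(1,1-dimethylallyl)phenol may react on (ring closure of the hydroxyl onto the alkene, or abnormal Claisen isomerisation of the side chain), or the silyl ether may not survive prolonged heating. The fallback sets out from 3, rearranges before silylation and traps the phenols as they form. Heating 3 with acetic anhydride and NaOAc in PhNEt2 at about 190 °C should give 2-methoxy-4-(2-methylbut-3-en-2-yl)-1,3-phenylene diacetate F4. K2CO3 in MeOH at 0 °C should free 2-methoxy-4-(2-methylbut-3-en-2-yl)benzene-1,3-diol F5. TIPSCl and imidazole should then silylate only the hydroxyl that is not flanked by the quaternary carbon, and the sequence comes back to the route at 6.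

Step 5. Electrophilic bromine may add to the terminal alkene, or substitution next to the bulky silyl ether may be slow and unselective. The fallback sets out from 7 and lets a free phenol direct the halogen. TBAF in THF at 0 °C should remove the silyl group to give 2,3-dimethoxy-4-(2-methylbut-3-en-2-yl)phenol F6. NBS with catalytic iPr2NH in CH2Cl2 at −78 °C should brominate the only open ortho position (the para position is blocked) much faster than the alkene can react, giving 6-bromo-2,3-dimethoxy-4-(2-methylbut-3-en-2-yl)phenol F7. TIPSOTf and 2,6-lutidine in CH2Cl2 should re-silylate the hindered phenol, and the sequence comes back to the route at 8.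

**Further compounds**

F1 | step 12 | (S)-4-benzyl-3-[(2S,3S)-3-{2-bromo-4-[(triisopropylsilyl)oxy]phenyl}-2-{3,4-dimethoxy-5-(2-methylbut-3-en-2-yl)-2-[(triisopropylsilyl)oxy]phenyl}-3-[(triethylsilyl)oxy]propanoyl]oxazolidin-2-one | C=CC(C)(C)c1cc([C@H](C(=O)N2C(=O)OC[C@@H]2Cc2ccccc2)[C@H](O[Si](CC)(CC)CC)c2ccc(O[Si](C(C)C)(C(C)C)C(C)C)cc2Br)c(O[Si](C(C)C)(C(C)C)C(C)C)c(OC)c1OC
F2 | step 12 | (2R,3S)-3-{2-bromo-4-[(triisopropylsilyl)oxy]phenyl}-2-{3,4-dimethoxy-5-(2-methylbut-3-en-2-yl)-2-[(triisopropylsilyl)oxy]phenyl}-3-[(triethylsilyl)oxy]propan-1-ol | C=CC(C)(C)c1cc([C@H](CO)[C@H](O[Si](CC)(CC)CC)c2ccc(O[Si](C(C)C)(C(C)C)C(C)C)cc2Br)c(O[Si](C(C)C)(C(C)C)C(C)C)c(OC)c1OC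
F3 | step 12 | triethyl{[(3R,4S)-3-{3,4-dimethoxy-5-(2-methylbut-3-en-2-yl)-2-[(triisopropylsilyl)oxy]phenyl}-7-[(triisopropylsilyl)oxy]chroman-4-yl]oxy}silane | C=CC(C)(C)c1cc([C@@H]2COc3cc(O[Si](C(C)C)(C(C)C)C(C)C)ccc3[C@H]2O[Si](CC)(CC)CC)c(O[Si](C(C)C)(C(C)C)C(C)C)c(OC)c1OC
F4 | step 3 | 2-methoxy-4-(2-methylbut-3-en-2-yl)-1,3-phenylene diacetate | C=CC(C)(C)c1ccc(OC(C)=O)c(OC)c1OC(C)=O
F5 | step 3 | 2-methoxy-4-(2-methylbut-3-en-2-yl)benzene-1,3-diol | C=CC(C)(C)c1ccc(O)c(OC)c1O
F6 | step 5 | 2,3-dimethoxy-4-(2-methylbut-3-en-2-yl)phenol | C=CC(C)(C)c1ccc(O)c(OC)c1OC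
F7 | step 5 | 6-bromo-2,3-dimethoxy-4-(2-methylbut-3-en-2-yl)phenol | C=CC(C)(C)c1cc(Br)c(O)c(OC)c1OC
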